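**Plan**

- Retrosynthesis: the two MOM ethers come off last. The pyranone ring (ring C) is then cut at both of its bonds to ring A, O1–C8a and C4–C4a. This leaves an aryne at C4a/C8a and the four atoms O1–C2–C3–C4 closed on themselves as a β-lactone.
- Enabling feature: O1 and the C4 carbonyl sit on neighbouring ring-A carbons (C8a and C4a) with the C5 oxygen beside C4a. This is the footprint of an aryne that has entered an O–C(=O) bond, and O1–C2–C3–C4(=O) is a 3-aryl-3-hydroxypropanoic acid that closes to a strained oxetan-2-one.
- Forward: ring A is elaborated into an ortho-silylaryl triflate (geranyl between the two OMOM groups, then oxygen, silicon and triflate by directed metalations). The lactone is made separately. Ring C then arises from the four-membered lactone by ring expansion to six atoms, and deprotection ends the route.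
- Stereochemistry: C2 (S) is set by asymmetric transfer hydrogenation of a β-keto ester and carried through lactonisation and insertion, in neither of which a bond to C2 is made or broken. The E alkene comes from geranyl bromide.

Key step: step 9

Remark: geranyl stands for (2E)-3,7-dimethylocta-2,6-dien-1-yl; the target is read from its SMILES as the (2S)-flavanone with the E side-chain alkene.

**Route**

Step 1
Reactants: 1 1,3-bis(methoxymethoxy)benzene; 2 geranyl bromide
Product: 4 2-geranyl-1,3-bis(methoxymethoxy)benzene, via aryllithium 3 (not isolated)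
Conditions: n-BuLi, THF, 0 °C to rt; CuBr·SMe2 (10 mol %), then 2, −78 °C to rt
Reagents that add atoms: none
Why: Directed ortho-metalation, in which the two MOM ethers cooperate to make C2 the most acidic ring position; copper-catalysed SN2 allylation of the aryllithium with the primary allylic bromide should give the linear product with the E geometry of 2 retained.

Step 2
Reactants: 4 2-geranyl-1,3-bis(methoxymethoxy)benzene
Product: 7 3-geranyl-2,4-bis(methoxymethoxy)phenol, via aryllithium 5 (not isolated), via dimethyl arylboronate 6 (not isolated)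
Conditions: n-BuLi, TMEDA, THF, −20 to 0 °C; B(OMe)3, −78 °C to rt; 30% H2O2, aq NaOH, 0 °C
Reagents that add atoms: hydrogen peroxide OO
Why: A second MOM-directed ortho-metalation can only take place at C4 (C6 is the same by symmetry), and borate trapping followed by peroxide oxidation (1,2-aryl shift from boron to oxygen) should place the hydroxyl there while basic peroxide leaves the unactivated trisubstituted alkenes untouched.

Step 3
Reactants: 7 3-geranyl-2,4-bis(methoxymethoxy)phenol
Product: 8 3-geranyl-2,4-bis(methoxymethoxy)phenyl N-isopropylcarbamate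
Conditions: i-PrNCO, Et3N (cat.), CH2Cl2, rt
Reagents that add atoms: isopropyl isocyanate CC(C)N=C=O
Why: Base-catalysed addition of the phenol to the isocyanate gives the N-monoalkyl carbamate, a directing group for ortho-metalation that can later be removed by E1cB elimination under mild conditions.

Step 4
Reactants: 8 3-geranyl-2,4-bis(methoxymethoxy)phenyl N-isopropylcarbamate
Product: 12 3-geranyl-2,4-bis(methoxymethoxy)-6-(trimethylsilyl)phenyl N-isopropylcarbamate, via N-silyl carbamate 9 (not isolated), via ortho-lithio N-silyl carbamate 10 (not isolated), via N-silyl C-silyl carbamate 11 (not isolated)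
Conditions: TBSOTf, TMEDA, Et2O, 0 °C to rt; n-BuLi, TMEDA, −78 °C; TMSCl, −78 °C to rt; aq NaHSO4 quench, 0 °C
Reagents that add atoms: chlorotrimethylsilane C[Si](C)(C)Cl
Why: In-situ N-silylation turns the carbamate into a strong directing group that resists attack at its carbonyl, so carbamate-directed ortho-metalation at −78 °C should take place at the only free ortho position C6 faster than at the ring C–H beside OMOM or at the side-chain methylene, and TMSCl traps the anion; the N–Si bond is hydrolysed on work-up.

Step 5
Reactants: 12 3-geranyl-2,4-bis(methoxymethoxy)-6-(trimethylsilyl)phenyl N-isopropylcarbamate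
Product: 14 3-geranyl-2,4-bis(methoxymethoxy)-6-(trimethylsilyl)phenyl trifluoromethanesulfonate, via ortho-silyl phenol 13 (not isolated)
Conditions: Et2NH, DBU, MeCN, 40 °C; then PhNTf2, rt
Reagents that add atoms: N-phenylbis(trifluoromethanesulfonimide) O=S(=O)(N(c1ccccc1)S(=O)(=O)C(F)(F)F)C(F)(F)F
Why: DBU-induced E1cB loss of isopropyl isocyanate (trapped by Et2NH as a urea) frees the hindered phenoxide, which is sulfonylated in the same flask to give the fluoride-triggered aryne precursor (ortho-silylaryl triflate).

Step 6
Reactants: 15 ethyl 3-(3,4-dimethoxyphenyl)-3-oxopropanoate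
Product: 16 ethyl (3S)-3-(3,4-dimethoxyphenyl)-3-hydroxypropanoate
Conditions: RuCl[(S,S)-TsDPEN](p-cymene) (1 mol %), HCO2H/Et3N 5:2, 30 °C
Reagents that add atoms: none
Why: Noyori-type asymmetric transfer hydrogenation of an aryl ketone, in which the (S,S)-TsDPEN ruthenium hydride delivers hydride in a six-membered transition state (aryl CH–π contact with the arene ligand) to the face that gives (S)-1-arylalkanols, which sets the future C2 as S.

Step 7
Reactants: 16 ethyl (3S)-3-(3,4-dimethoxyphenyl)-3-hydroxypropanoate
Product: 17 (3S)-3-(3,4-dimethoxyphenyl)-3-hydroxypropanoic acid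
Conditions: LiOH, THF/H2O, 0 °C; then 1 M HCl to pH 3, 0 °C
Reagents that add atoms: lithium hydroxide [Li+].[OH-]
Why: Saponification at 0 °C followed by cold acidification should give the acid without retro-aldol cleavage or dehydration; the stereocentre is not involved.

Step 8
Reactants: 17 (3S)-3-(3,4-dimethoxyphenyl)-3-hydroxypropanoic acid
Product: 18 (4S)-4-(3,4-dimethoxyphenyl)oxetan-2-one
Conditions: PhSO2Cl, pyridine, 0 °C; cold neutral work-up, used at once without chromatography
Reagents that add atoms: none
Why: β-Lactonisation by carboxyl activation (mixed sulfonic anhydride, 4-exo-trig attack of the hydroxyl on the acyl carbon) leaves the C–O bond at the stereocentre untouched, so the S configuration is retained.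

Step 9
Reactants: 14 3-geranyl-2,4-bis(methoxymethoxy)-6-(trimethylsilyl)phenyl trifluoromethanesulfonate; 18 (4S)-4-(3,4-dimethoxyphenyl)oxetan-2-one (2 equiv)
Product: 20 (2S)-2-(3,4-dimethoxyphenyl)-6-geranyl-5,7-bis(methoxymethoxy)chroman-4-one, via aryne 19 (not isolated)
Conditions: KF, 18-crown-6, THF, 0 °C to rt
Reagents that add atoms: none
Why: Proposed new method: fluoride attack at silicon in 14 expels triflate to give aryne 19, while reversible acyl–oxygen cleavage of the strained lactone by fluoride exposes the C2 alkoxide as an acyl fluoride; the alkoxide adds to the aryne carbon remote from the flanking OMOM group and the aryl anion formed beside that OMOM attacks the acyl carbon, so the two arene carbons are inserted into the O–C(=O) bond and the four-membered ring becomes the six-membered pyranone (direct O-arylation of the lactone oxygen followed by a 1,3-acyl shift would lead to the same product). The closest known reaction types are the fluoride-induced insertion of arynes into the N–C(=O) bond of amides and cyclic ureas (a ring expansion by two atoms), their insertion into the C–O bond of epoxides, and the coupling of arynes with carboxylic acids, which gives ortho-hydroxyaryl ketones by the same O-arylation and acyl transfer. Ring C is completed by C4a–C4 bond formation, a 6-exo-trig addition–elimination at the acyl carbon after the O1–C8a bond has formed. No new stereocentre is created: C2 is that of the lactone and none of its bonds is broken, so S is carried over with retention. The step needs O1 at C8a and the acyl carbon at C4a and not the reverse, which the inductively withdrawing C5 OMOM group beside the triple bond should secure by making the distal carbon the electrophilic one and by stabilising the anion next to itself; it also needs acyl–oxygen and not benzylic alkyl–oxygen cleavage of the lactone, which the hard nucleophile and the low temperature should favour.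

Step 10
Reactants: 20 (2S)-2-(3,4-dimethoxyphenyl)-6-geranyl-5,7-bis(methoxymethoxy)chroman-4-one
Product: 21 (2S)-2-(3,4-dimethoxyphenyl)-6-geranyl-5,7-dihydroxychroman-4-one (target)
Conditions: 3 M aq HCl, MeOH, 40 °C
Reagents that add atoms: none
Why: Acid-catalysed acetal solvolysis (transfer of the methoxymethyl groups to methanol) should free both phenols under conditions of the kind used for prenylated flavanones, mild enough to avoid addition of the phenols to the side-chain alkene and free of base, so that C2 is not epimerised by ring opening.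

**Compound list**

1 | 1,3-bis(methoxymethoxy)benzene | COCOc1cccc(OCOC)c1 | starting material
2 | geranyl bromide, (2E)-1-bromo-3,7-dimethylocta-2,6-diene | BrC/C=C(\C)CCC=C(C)C | starting material
3 | [2,6-bis(methoxymethoxy)phenyl]lithium | [Li]c1c(OCOC)cccc1OCOC | intermediate
4 | 2-geranyl-1,3-bis(methoxymethoxy)benzene | COCOc1cccc(OCOC)c1C/C=C(\C)CCC=C(C)C | intermediate
5 | [3-geranyl-2,4-bis(methoxymethoxy)phenyl]lithium | [Li]c1ccc(OCOC)c(C/C=C(\C)CCC=C(C)C)c1OCOC | intermediate
6 | dimethyl [3-geranyl-2,4-bis(methoxymethoxy)phenyl]boronate | COB(OC)c1ccc(OCOC)c(C/C=C(\C)CCC=C(C)C)c1OCOC | intermediate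
7 | 3-geranyl-2,4-bis(methoxymethoxy)phenol | Oc1ccc(OCOC)c(C/C=C(\C)CCC=C(C)C)c1OCOC | intermediate
8 | 3-geranyl-2,4-bis(methoxymethoxy)phenyl N-isopropylcarbamate | CC(C)NC(=O)Oc1ccc(OCOC)c(C/C=C(\C)CCC=C(C)C)c1OCOC | intermediate
9 | 3-geranyl-2,4-bis(methoxymethoxy)phenyl N-(tert-butyldimethylsilyl)-N-isopropylcarbamate | CC(C)N(C(=O)Oc1ccc(OCOC)c(C/C=C(\C)CCC=C(C)C)c1OCOC)[Si](C)(C)C(C)(C)C | intermediate
10 | 6-lithio derivative of 9 | CC(C)N(C(=O)Oc1c([Li])cc(OCOC)c(C/C=C(\C)CCC=C(C)C)c1OCOC)[Si](C)(C)C(C)(C)C | intermediate
11 | 6-(trimethylsilyl) derivative of 9 | CC(C)N(C(=O)Oc1c([Si](C)(C)C)cc(OCOC)c(C/C=C(\C)CCC=C(C)C)c1OCOC)[Si](C)(C)C(C)(C)C | intermediate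
12 | 3-geranyl-2,4-bis(methoxymethoxy)-6-(trimethylsilyl)phenyl N-isopropylcarbamate | CC(C)NC(=O)Oc1c([Si](C)(C)C)cc(OCOC)c(C/C=C(\C)CCC=C(C)C)c1OCOC | intermediate
13 | 3-geranyl-2,4-bis(methoxymethoxy)-6-(trimethylsilyl)phenol | Oc1c([Si](C)(C)C)cc(OCOC)c(C/C=C(\C)CCC=C(C)C)c1OCOC | intermediate
14 | 3-geranyl-2,4-bis(methoxymethoxy)-6-(trimethylsilyl)phenyl trifluoromethanesulfonate | FC(F)(F)S(=O)(=O)Oc1c([Si](C)(C)C)cc(OCOC)c(C/C=C(\C)CCC=C(C)C)c1OCOC | intermediate
15 | ethyl 3-(3,4-dimethoxyphenyl)-3-oxopropanoate | CCOC(=O)CC(=O)c1ccc(OC)c(OC)c1 | starting material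
16 | ethyl (3S)-3-(3,4-dimethoxyphenyl)-3-hydroxypropanoate | COc1ccc([C@@H](O)CC(=O)OCC)cc1OC | intermediate
17 | (3S)-3-(3,4-dimethoxyphenyl)-3-hydroxypropanoic acid | COc1ccc([C@@H](O)CC(=O)O)cc1OC | intermediate
18 | (4S)-4-(3,4-dimethoxyphenyl)oxetan-2-one | COc1ccc([C@@H]2CC(=O)O2)cc1OC | intermediate
19 | 4-geranyl-3,5-bis(methoxymethoxy)-1,2-didehydrobenzene (aryne) | C1#CC=C(OCOC)C(C/C=C(\C)CCC=C(C)C)=C1OCOC | intermediate
20 | (2S)-2-(3,4-dimethoxyphenyl)-6-geranyl-5,7-bis(methoxymethoxy)chroman-4-one | COc1ccc([C@@H]2CC(=O)c3c(cc(OCOC)c(C/C=C(\C)CCC=C(C)C)c3OCOC)O2)cc1OC | intermediate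
21 | (2S)-2-(3,4-dimethoxyphenyl)-6-geranyl-5,7-dihydroxychroman-4-one | COc1ccc([C@@H]2CC(=O)c3c(cc(O)c(C/C=C(\C)CCC=C(C)C)c3O)O2)cc1OC | target

**Totals**

Total step count: 10. Longest linear sequence: 7 steps (steps 1 to 5, 9 and 10); the lactone branch (steps 6 to 8) joins at step 9.

**Steps most likely to fail**

Step 9. The lactone may be consumed by alkyl–oxygen cleavage or by ionisation at the electron-rich benzylic carbon instead of acyl–oxygen cleavage. Anionic oligomerisation and β-elimination may outrun capture of the alkoxide by the aryne. The configuration at C2 may be lost by base-induced ring opening of the product.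
Fallback with known chemistry, setting out from 14 and coming back at 20: aryne 19 is generated from 14 with CsF in hot THF in the presence of acetic acid. O-arylation of the carboxylate at C8a and acyl shift to C4a (the known aryne–carboxylic acid coupling) should give 1-[3-geranyl-6-hydroxy-2,4-bis(methoxymethoxy)phenyl]ethan-1-one F1. Condensation with N,N-dimethylformamide dimethyl acetal gives the enaminone (2E)-3-(dimethylamino)-1-[3-geranyl-6-hydroxy-2,4-bis(methoxymethoxy)phenyl]prop-2-en-1-one F2. Mild acid treatment closes F2 with loss of dimethylamine to 6-geranyl-5,7-bis(methoxymethoxy)-4H-chromen-4-one F3. Enantioselective conjugate addition of 3,4-dimethoxyphenylboronic acid to F3 then gives 20; this uses Pd(OCOCF3)2 with a chiral tert-butyl pyridine–oxazoline ligand, or [Rh(OH)(cod)]2 with a chiral diene in a Hayashi–Miyaura addition, with the ligand enantiomer chosen for the S product.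

Step 8. Carboxyl activation or isolation may be overtaken by decarboxylative fragmentation to the styrene or by ionisation at the benzylic carbon.
Fallback, setting out from 16 and coming back at 20: the lactone is bypassed. The sodium alkoxide of 16 (NaH, THF, −20 °C) is added to aryne 19 generated from 14 (CsF, 18-crown-6). O-arylation at C8a followed by attack of the aryl anion on the ethyl ester should give 20 directly with loss of ethoxide. This is the open-chain counterpart of step 9 and of the same type as the aryne annulation of salicylate esters to xanthones. No new compound arises.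

Step 2. Deprotonation may occur at the benzylic and allylic methylene of the side chain instead of the ring C–H, and the electron-rich phenol may be over-oxidised.
Fallback, setting out from 4 and coming back at 20: iridium-catalysed C–H borylation of 4 ([Ir(OMe)(cod)]2, 4,4′-di-tert-butyl-2,2′-bipyridine, B2pin2) is governed by sterics and needs no strong base. It should borylate C5, the only ring C–H without an ortho substituent, to give 2-[4-geranyl-3,5-bis(methoxymethoxy)phenyl]-4,4,5,5-tetramethyl-1,3,2-dioxaborolane F4. Oxidation (H2O2, NaOH) gives 4-geranyl-3,5-bis(methoxymethoxy)phenol F5. The operations of steps 3 to 5 then follow: carbamoylation to 4-geranyl-3,5-bis(methoxymethoxy)phenyl N-isopropylcarbamate F6, ortho-silylation between the carbamate and an OMOM group to 4-geranyl-3,5-bis(methoxymethoxy)-2-(trimethylsilyl)phenyl N-isopropylcarbamate F7, and carbamate-to-triflate exchange to 4-geranyl-3,5-bis(methoxymethoxy)-2-(trimethylsilyl)phenyl trifluoromethanesulfonate F8. In F8 silicon and triflate have changed places relative to 14, but it gives the same aryne 19 and so rejoins the route at 20 in step 9.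

Further compounds
F1 | step 9 | 1-[3-geranyl-6-hydroxy-2,4-bis(methoxymethoxy)phenyl]ethan-1-one | CC(=O)c1c(O)cc(OCOC)c(C/C=C(\C)CCC=C(C)C)c1OCOC
F2 | step 9 | (2E)-3-(dimethylamino)-1-[3-geranyl-6-hydroxy-2,4-bis(methoxymethoxy)phenyl]prop-2-en-1-one | CN(C)/C=C/C(=O)c1c(O)cc(OCOC)c(C/C=C(\C)CCC=C(C)C)c1OCOC
F3 | step 9 | 6-geranyl-5,7-bis(methoxymethoxy)-4H-chromen-4-one | O=c1ccoc2cc(OCOC)c(C/C=C(\C)CCC=C(C)C)c(OCOC)c12
F0 | step 8 | none | none
F4 | step 2 | 2-[4-geranyl-3,5-bis(methoxymethoxy)phenyl]-4,4,5,5-tetramethyl-1,3,2-dioxaborolane | CC1(C)OB(OC1(C)C)c1cc(OCOC)c(C/C=C(\C)CCC=C(C)C)c(OCOC)c1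
F5 | step 2 | 4-geranyl-3,5-bis(methoxymethoxy)phenol | Oc1cc(OCOC)c(C/C=C(\C)CCC=C(C)C)c(OCOC)c1
F6 | step 2 | 4-geranyl-3,5-bis(methoxymethoxy)phenyl N-isopropylcarbamate | CC(C)NC(=O)Oc1cc(OCOC)c(C/C=C(\C)CCC=C(C)C)c(OCOC)c1
F7 | step 2 | 4-geranyl-3,5-bis(methoxymethoxy)-2-(trimethylsilyl)phenyl N-isopropylcarbamate | CC(C)NC(=O)Oc1cc(OCOC)c(C/C=C(\C)CCC=C(C)C)c(OCOC)c1[Si](C)(C)C
F8 | step 2 | 4-geranyl-3,5-bis(methoxymethoxy)-2-(trimethylsilyl)phenyl trifluoromethanesulfonate | FC(F)(F)S(=O)(=O)Oc1cc(OCOC)c(C/C=C(\C)CCC=C(C)C)c(OCOC)c1[Si](C)(C)C
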